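**Strategy.** Ring A is disconnected at C4a–C5 and C8–C8a. Its four contiguous oxygenated carbons C5, C6, C7 and C8 come from a squaric ester, fused onto the C4a–C8a edge of a preformed 2-arylpyran-4-one (ring C carrying ring B). In one thermal operation a 4-hydroxy-4-(pyranon-2-yl)cyclobutenone opens to a dienylketene and closes onto the pyranone. This forms C4a–C5 and delivers ring A as a 5,8-hydroquinone with O6 and O7 already in place. The precursor is the 1,2-adduct of the C6-magnesiated pyranone to bis(4-methoxybenzyl) squarate; ring B carries its hydroxyl as a benzyl ether.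

Key step: step 5

**Protecting-group logic.**
- The ring B hydroxyl travels as a benzyl ether. It survives the acid that closes the pyranone; an acetal would be lost there, and the freed phenol would close the 1,3-diketone to a chromone.
- O6 and O7 arrive from the squarate as 4-methoxybenzyl ethers. Acid removes them while the benzyl ether stays, so the methylation at O7 meets only the 6,7-catechol and the last step is a plain hydrogenolysis.
- A squaric ester with two different alkoxy groups was not chosen, because its two carbonyl groups would not be told apart in the addition.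

Assumption: the squarate diester is made in step 1 rather than bought, and cyclobutenone 10 is used as the racemate, since its only stereocentre becomes an arene carbon in step 5.

**Route**

Step 1
Reactants: 1 squaric acid
Product: 3 3,4-bis[(4-methoxybenzyl)oxy]cyclobut-3-ene-1,2-dione, via disilver squarate 2 (not isolated)
Conditions: Ag2O (1.05 equiv), MeCN, dark, rt; then 4-methoxybenzyl chloride (2.3 equiv), 4 Å MS, 40 °C
Reagents that add atoms: 4-methoxybenzyl chloride, COc1ccc(CCl)cc1
Why: Silver-assisted O-alkylation of a strongly acidic vinylogous carboxylic acid by a benzylic halide (ester formation from Ag2C4O4) should give the diester, since the squarate dianion offers only oxygen nucleophiles and the acid-sensitive 4-methoxybenzyl alcohol is never heated with acid; no stereocentre is formed.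

Step 2
Reactants: 4 2-hydroxy-6-methoxyacetophenone
Product: 5 1-[2-(benzyloxy)-6-methoxyphenyl]ethan-1-one
Conditions: BnBr (1.2 equiv), K2CO3 (2 equiv), DMF, 60 °C
Reagents that add atoms: benzyl bromide, BrCc1ccccc1
Why: Williamson ether synthesis on the phenoxide, whose hydrogen bond to the ketone is broken by carbonate in a dipolar aprotic solvent; no stereocentre is formed.

Step 3
Reactants: 5 1-[2-(benzyloxy)-6-methoxyphenyl]ethan-1-one; 6 methyl (E)-3-methoxyacrylate
Product: 8 2-[2-(benzyloxy)-6-methoxyphenyl]-4H-pyran-4-one, via methoxypentenedione 7 (not isolated)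
Conditions: LiN(SiMe3)2 (2.2 equiv), THF, −78 °C; 6 (1.2 equiv), −78 to 0 °C; then TFA, CH2Cl2, rt
Reagents that add atoms: none
Why: Crossed Claisen condensation of the methyl-ketone enolate with an ester that cannot enolise gives diketone 7, and trifluoroacetic acid then drives a 6-endo conjugate addition–elimination of the enol oxygen onto the β-methoxy enone (loss of methanol) to the pyranone, while the benzyl ether withstands the acid so that no free phenol can divert the diketone to a chromone; no stereocentre is formed.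

Step 4
Reactants: 8 2-[2-(benzyloxy)-6-methoxyphenyl]-4H-pyran-4-one; 3 3,4-bis[(4-methoxybenzyl)oxy]cyclobut-3-ene-1,2-dione
Product: 10 4-{6-[2-(benzyloxy)-6-methoxyphenyl]-4-oxo-4H-pyran-2-yl}-4-hydroxy-2,3-bis[(4-methoxybenzyl)oxy]cyclobut-2-en-1-one (racemate), via pyranonylmagnesium chloride 9 (not isolated)
Conditions: TMPMgCl·LiCl (1.15 equiv), THF, −40 °C; cannulated into 3 (1.3 equiv), THF, −78 to −40 °C; sat. aq NH4Cl
Reagents that add atoms: none
Why: Deprotonative magnesiation by a hindered amide base should remove the pyranone C6 hydrogen, the only ring hydrogen next to the ring oxygen (the position metalated in chromones at C2), and the α-alkoxyalkenyl Grignard reagent then undergoes 1,2-addition to one of the two equivalent ketone carbonyls of the squaric ester at low temperature; the new carbinol stereocentre forms as a racemate and is erased in step 5.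

Step 5
Reactants: 10 4-{6-[2-(benzyloxy)-6-methoxyphenyl]-4-oxo-4H-pyran-2-yl}-4-hydroxy-2,3-bis[(4-methoxybenzyl)oxy]cyclobut-2-en-1-one (racemate)
Product: 13 2-[2-(benzyloxy)-6-methoxyphenyl]-5,8-dihydroxy-6,7-bis[(4-methoxybenzyl)oxy]-4H-chromen-4-one, via dienylketene 11 (not isolated), via cyclohexadienone 12 (not isolated)
Conditions: toluene (0.02 M, degassed), 110 °C, argon
Reagents that add atoms: none
Why: Moore ring expansion: thermal conrotatory 4π ring opening of the cyclobutenone, with the donor hydroxyl turning outward, gives (Z)-dienylketene 11 in which the pyranone C=C lies next to the ketene. A thermal disrotatory 6π electrocyclisation then joins the ketene carbon (future C5) to the pyranone CH carbon (future C4a), closing the six-membered ring A as dienone 12, whose C4a hydrogen, flanked by two carbonyl groups, moves to oxygen to give the aromatic 5,8-hydroquinone 13. The closest known reaction type is the rearrangement of 4-alkenyl-, 4-aryl- and 4-heteroaryl-4-hydroxycyclobutenones to hydroquinones and quinones, to which the pyranonyl case adds a new member. No stereocentre remains, because the carbinol carbon and the transient C4a centre both become trigonal. The step needs torquoselectivity (pyranonyl inward), which the outward preference of the hydroxyl secures, and carbon–carbon closure rather than capture of the ketene by oxygen; the latter is favoured because the hydroxyl points away from the ketene in 11 and because the attacking carbon is the nucleophilic β-carbon of the O1–C8a=C4a enol ether meeting the electrophilic ketene carbon.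

Step 6
Reactants: 13 2-[2-(benzyloxy)-6-methoxyphenyl]-5,8-dihydroxy-6,7-bis[(4-methoxybenzyl)oxy]-4H-chromen-4-one
Product: 14 2-[2-(benzyloxy)-6-methoxyphenyl]-5,8-dimethoxy-6,7-bis[(4-methoxybenzyl)oxy]-4H-chromen-4-one
Conditions: MeI (4 equiv), K2CO3 (4 equiv), DMF, 45 °C, argon
Reagents that add atoms: iodomethane, CI
Why: Williamson O-methylation of both phenols, the chelated 5-hydroxyl needing the excess of iodomethane and the dipolar solvent, while the benzyl-type ethers are inert to carbonate and exclusion of air keeps the hydroquinone from oxidising to the quinone before it is alkylated.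

Step 7
Reactants: 14 2-[2-(benzyloxy)-6-methoxyphenyl]-5,8-dimethoxy-6,7-bis[(4-methoxybenzyl)oxy]-4H-chromen-4-one
Product: 15 2-[2-(benzyloxy)-6-methoxyphenyl]-6,7-dihydroxy-5,8-dimethoxy-4H-chromen-4-one
Conditions: TFA (10 vol%), 1,3-dimethoxybenzene (6 equiv), CH2Cl2, 0 °C
Reagents that add atoms: none
Why: Acidolysis (SN1 ether cleavage) of the two 4-methoxybenzyl aryl ethers runs through the stabilised 4-methoxybenzyl cation, which the electron-rich arene traps by Friedel–Crafts alkylation before it can attack ring B, whereas the plain benzyl ether and the methyl ethers, the peri 5-methoxy included, do not ionise in a Brønsted acid of this strength.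

Step 8
Reactants: 15 2-[2-(benzyloxy)-6-methoxyphenyl]-6,7-dihydroxy-5,8-dimethoxy-4H-chromen-4-one
Product: 16 2-[2-(benzyloxy)-6-methoxyphenyl]-6-hydroxy-5,7,8-trimethoxy-4H-chromen-4-one
Conditions: MeI (1.1 equiv), KHCO3 (1.5 equiv), DMF, 35 °C, argon
Reagents that add atoms: iodomethane, CI
Why: Chemoselective Williamson methylation under acidity control: the 7-hydroxyl, para to the C4a–C4 carbonyl, is a vinylogous carboxylic acid and the only phenol that hydrogencarbonate ionises to a useful extent, and once it is ionised the neighbouring 6-hydroxyl (para to the ring oxygen, meta to the carbonyl) is even less ready to lose its proton, so one equivalent of iodomethane should be taken up at O7.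

Step 9
Reactants: 16 2-[2-(benzyloxy)-6-methoxyphenyl]-6-hydroxy-5,7,8-trimethoxy-4H-chromen-4-one
Product: 17 6-hydroxy-2-(2-hydroxy-6-methoxyphenyl)-5,7,8-trimethoxy-4H-chromen-4-one (6,2'-dihydroxy-5,7,8,6'-tetramethoxyflavone)
Conditions: H2 (1 atm), Pd/C (10 wt% Pd), EtOAc–MeOH, rt
Reagents that add atoms: none
Why: Catalytic hydrogenolysis of the aryl benzyl ether on palladium frees the 2'-hydroxyl, the chromone double bond and the methyl ethers being untouched at one atmosphere and room temperature.

**Compound list**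

1 | squaric acid (3,4-dihydroxycyclobut-3-ene-1,2-dione) | OC1=C(O)C(=O)C1=O | starting material
2 | disilver squarate (Ag2C4O4) | [Ag+].[Ag+].[O-]C1=C([O-])C(=O)C1=O | intermediate
3 | 3,4-bis[(4-methoxybenzyl)oxy]cyclobut-3-ene-1,2-dione | COc1ccc(COC2=C(OCc3ccc(OC)cc3)C(=O)C2=O)cc1 | intermediate
4 | 2-hydroxy-6-methoxyacetophenone | CC(=O)c1c(O)cccc1OC | starting material
5 | 1-[2-(benzyloxy)-6-methoxyphenyl]ethan-1-one | CC(=O)c1c(OCc2ccccc2)cccc1OC | intermediate
6 | methyl (E)-3-methoxyacrylate | CO/C=C/C(=O)OC | starting material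
7 | (E)-1-[2-(benzyloxy)-6-methoxyphenyl]-5-methoxypent-4-ene-1,3-dione (largely enolised) | CO/C=C/C(=O)CC(=O)c1c(OCc2ccccc2)cccc1OC | intermediate
8 | 2-[2-(benzyloxy)-6-methoxyphenyl]-4H-pyran-4-one | COc1cccc(OCc2ccccc2)c1-c1cc(=O)cco1 | intermediate
9 | {6-[2-(benzyloxy)-6-methoxyphenyl]-4-oxo-4H-pyran-2-yl}magnesium chloride, LiCl complex | COc1cccc(OCc2ccccc2)c1-c1cc(=O)cc([Mg]Cl)o1.[Li+].[Cl-] | intermediate
10 | 4-{6-[2-(benzyloxy)-6-methoxyphenyl]-4-oxo-4H-pyran-2-yl}-4-hydroxy-2,3-bis[(4-methoxybenzyl)oxy]cyclobut-2-en-1-one (racemate) | O=C1C(OCc2ccc(OC)cc2)=C(OCc2ccc(OC)cc2)C1(O)c1cc(=O)cc(-c2c(OC)cccc2OCc2ccccc2)o1 | intermediate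
11 | (Z)-4-{6-[2-(benzyloxy)-6-methoxyphenyl]-4-oxo-4H-pyran-2-yl}-4-hydroxy-2,3-bis[(4-methoxybenzyl)oxy]buta-1,3-dien-1-one | O=C=C(OCc1ccc(OC)cc1)/C(OCc1ccc(OC)cc1)=C(/O)c1cc(=O)cc(-c2c(OC)cccc2OCc2ccccc2)o1 | intermediate
12 | 2-[2-(benzyloxy)-6-methoxyphenyl]-8-hydroxy-6,7-bis[(4-methoxybenzyl)oxy]-4aH-chromene-4,5-dione (racemate) | O=C1C(OCc2ccc(OC)cc2)=C(OCc2ccc(OC)cc2)C(O)=C2OC(-c3c(OC)cccc3OCc3ccccc3)=CC(=O)C12 | intermediate
13 | 2-[2-(benzyloxy)-6-methoxyphenyl]-5,8-dihydroxy-6,7-bis[(4-methoxybenzyl)oxy]-4H-chromen-4-one | COc1cccc(OCc2ccccc2)c1-c1cc(=O)c2c(O)c(OCc3ccc(OC)cc3)c(OCc3ccc(OC)cc3)c(O)c2o1 | intermediate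
14 | 2-[2-(benzyloxy)-6-methoxyphenyl]-5,8-dimethoxy-6,7-bis[(4-methoxybenzyl)oxy]-4H-chromen-4-one | COc1cccc(OCc2ccccc2)c1-c1cc(=O)c2c(OC)c(OCc3ccc(OC)cc3)c(OCc3ccc(OC)cc3)c(OC)c2o1 | intermediate
15 | 2-[2-(benzyloxy)-6-methoxyphenyl]-6,7-dihydroxy-5,8-dimethoxy-4H-chromen-4-one | COc1cccc(OCc2ccccc2)c1-c1cc(=O)c2c(OC)c(O)c(O)c(OC)c2o1 | intermediate
16 | 2-[2-(benzyloxy)-6-methoxyphenyl]-6-hydroxy-5,7,8-trimethoxy-4H-chromen-4-one | COc1cccc(OCc2ccccc2)c1-c1cc(=O)c2c(OC)c(O)c(OC)c(OC)c2o1 | intermediate
17 | 6-hydroxy-2-(2-hydroxy-6-methoxyphenyl)-5,7,8-trimethoxy-4H-chromen-4-one (6,2'-dihydroxy-5,7,8,6'-tetramethoxyflavone) | COc1cccc(O)c1-c1cc(=O)c2c(OC)c(O)c(OC)c(OC)c2o1 | target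

**Step count and risks**

Total steps: 9. Longest linear sequence: 8 steps (steps 2 to 9, from 4 to 17).

Steps most likely to fail:

1. Step 5 (key step). The ketene may be diverted before the carbon–carbon closure: after leakage of the alkene geometry the tertiary hydroxyl can capture it to give a five-membered lactone, and the hydroquinone may oxidise as it forms. The fallback sets out from 10 and caps the carbinol. Silylation with Et3SiOSO2CF3 and 2,6-lutidine in CH2Cl2 at −78 °C should give 4-{6-[2-(benzyloxy)-6-methoxyphenyl]-4-oxo-4H-pyran-2-yl}-2,3-bis[(4-methoxybenzyl)oxy]-4-[(triethylsilyl)oxy]cyclobut-2-en-1-one F1. This ether cannot lactonise and tolerates longer heating in toluene or p-xylene. The same opening and closure, known for 4-silyloxycyclobutenones, should then give 2-[2-(benzyloxy)-6-methoxyphenyl]-5-hydroxy-6,7-bis[(4-methoxybenzyl)oxy]-8-[(triethylsilyl)oxy]-4H-chromen-4-one F2, a monoprotected hydroquinone that does not oxidise. Tetrabutylammonium fluoride buffered with acetic acid in THF at 0 °C removes the aryl silyl ether, and the route is rejoined at 13.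

2. Step 4. The magnesiated pyranone may be lost before it meets the squarate, by addition to the carbonyl of pyranone not yet metalated or by ring opening after metalation next to the carbonyl, or the metalation may stay incomplete. The fallback sets out from 8 and separates metalation from addition. Zincation with TMPZnCl·LiCl in THF at 25 °C should give {6-[2-(benzyloxy)-6-methoxyphenyl]-4-oxo-4H-pyran-2-yl}zinc chloride F3, which is stable at room temperature and inert toward the pyranone carbonyl. Iodine then gives 2-[2-(benzyloxy)-6-methoxyphenyl]-6-iodo-4H-pyran-4-one F4, which is isolated so that its regiochemistry can be checked. Iodine–magnesium exchange with iPrMgCl·LiCl in THF at −78 °C regenerates 9 cold and within minutes, and addition of 3 followed by aqueous NH4Cl rejoins the route at 10.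

3. Step 8. Methylation may spill over to O6 or to both catechol oxygens. The fallback sets out from 15 and takes its selectivity from acyl cleavage instead of alkylation. Acetic anhydride in pyridine should give 2-[2-(benzyloxy)-6-methoxyphenyl]-5,8-dimethoxy-4-oxo-4H-chromene-6,7-diyl diacetate F5. Thiophenol with imidazole in N-methylpyrrolidinone at 0 °C cleaves the acetate of the more acidic 7-oxygen, the better leaving group, to give 2-[2-(benzyloxy)-6-methoxyphenyl]-7-hydroxy-5,8-dimethoxy-4-oxo-4H-chromen-6-yl acetate F6. Acetyl migration is not a concern here, since the isomer with the free 7-oxygen is also the more stable one. Neutral methylation of the single free hydroxyl with (trimethylsilyl)diazomethane in toluene–methanol gives 2-[2-(benzyloxy)-6-methoxyphenyl]-5,7,8-trimethoxy-4-oxo-4H-chromen-6-yl acetate F7. K2CO3 in methanol removes the acetate, and the route is rejoined at 16.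

Further compounds
F1 | step 5 | 4-{6-[2-(benzyloxy)-6-methoxyphenyl]-4-oxo-4H-pyran-2-yl}-2,3-bis[(4-methoxybenzyl)oxy]-4-[(triethylsilyl)oxy]cyclobut-2-en-1-one (racemate) | O=C1C(OCc2ccc(OC)cc2)=C(OCc2ccc(OC)cc2)C1(O[Si](CC)(CC)CC)c1cc(=O)cc(-c2c(OC)cccc2OCc2ccccc2)o1
F2 | step 5 | 2-[2-(benzyloxy)-6-methoxyphenyl]-5-hydroxy-6,7-bis[(4-methoxybenzyl)oxy]-8-[(triethylsilyl)oxy]-4H-chromen-4-one | COc1cccc(OCc2ccccc2)c1-c1cc(=O)c2c(O)c(OCc3ccc(OC)cc3)c(OCc3ccc(OC)cc3)c(O[Si](CC)(CC)CC)c2o1
F3 | step 4 | {6-[2-(benzyloxy)-6-methoxyphenyl]-4-oxo-4H-pyran-2-yl}zinc chloride, LiCl complex | COc1cccc(OCc2ccccc2)c1-c1cc(=O)cc([Zn]Cl)o1.[Li+].[Cl-]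
F4 | step 4 | 2-[2-(benzyloxy)-6-methoxyphenyl]-6-iodo-4H-pyran-4-one | COc1cccc(OCc2ccccc2)c1-c1cc(=O)cc(I)o1
F5 | step 8 | 2-[2-(benzyloxy)-6-methoxyphenyl]-5,8-dimethoxy-4-oxo-4H-chromene-6,7-diyl diacetate | COc1cccc(OCc2ccccc2)c1-c1cc(=O)c2c(OC)c(OC(C)=O)c(OC(C)=O)c(OC)c2o1
F6 | step 8 | 2-[2-(benzyloxy)-6-methoxyphenyl]-7-hydroxy-5,8-dimethoxy-4-oxo-4H-chromen-6-yl acetate | COc1cccc(OCc2ccccc2)c1-c1cc(=O)c2c(OC)c(OC(C)=O)c(O)c(OC)c2o1
F7 | step 8 | 2-[2-(benzyloxy)-6-methoxyphenyl]-5,7,8-trimethoxy-4-oxo-4H-chromen-6-yl acetate | COc1cccc(OCc2ccccc2)c1-c1cc(=O)c2c(OC)c(OC(C)=O)c(OC)c(OC)c2o1
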